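(The readings were computed for substances that don't exist; noise was put on by code.)

**Minutes: which flask gives the most bis adduct?**

| flask | substrate | coupling partner | temperature | remark | time |
|---|---|---|---|---|---|
| green | 0.20 M | 0.75 M | 35 °C | run made earlier |  |
| violet | 0.45 M | 0.75 M | 70 °C | run made earlier |  |
| delta | 0.30 M | 0.750 M |  | at 40 °C until 80 s, from then on at 100 °C | 2.5 min |
| gamma | 0.30 M | 0.750 M | 100 °C |  | 2.5 min |
| beta | 0.30 M | 0.750 M | 70 °C |  | 2.5 min |
| eta | 0.30 M | 0.750 M | 40 °C |  | 2.5 min |

| run | time / min | bis adduct / % | substrate / % |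
|---|---|---|---|
| green | 4.00 | 0.9 | 83.4 |
| green | 6.00 | 2.7 | 76.7 |
| green | 8.00 | 3.4 | 70.7 |
| green | 12.0 | 7.0 | 60.4 |
| green | 20.0 | 12.1 | 44.4 |
| green | 30.0 | 17.5 | 31.1 |
| green | 50.0 | 22.0 | 16.9 |
| violet | 0.667 | 1.3 | 77.1 |
| violet | 1.33 | 4.0 | 61.9 |
| violet | 2.00 | 5.2 | 51.2 |
| violet | 4.00 | 9.2 | 32.4 |
| violet | 6.00 | 10.7 | 24.4 |
| violet | 8.00 | 12.6 | 19.1 |

(scatter of a reading: 0.3 percentage points)

- the best flask by amount of bis adduct, in percent of the substrate charged; "all alike" if 1.5 percentage points covers them all (delta / gamma / beta / eta / all alike)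
- amount of bis adduct at the end, in percent of the substrate charged, delta
- amount of bis adduct at the end, in percent of the substrate charged, gamma
- amount of bis adduct at the end, in percent of the substrate charged, beta
- amount of bis adduct at the end, in percent of the substrate charged, eta

- the numbers in the tables scatter with a standard deviation of 0.3 percentage points

The meeting opened from a one-step world, in which substrate and coupling partner give bis adduct directly. The chair objected that the green run had lost 16.6% of its substrate after 4.00 min but showed 0.9% bis adduct, so at least one step lies between.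

A colleague proposed a clock for the substrate. The first readings, taken while the coupling partner stands near its charge (pseudo-first-order), give a loss of 0.0454 min⁻¹ in the green run and 0.390 min⁻¹ in the violet run. That means an activation energy near 54.0 kJ mol⁻¹, so 1.79 min⁻¹ at 100 °C and 0.0635 min⁻¹ at 40 °C. Gamma then counts 4.47 lifetimes. This count, the minutes at each temperature times the loss rate there, added over the stretches, puts delta at 2.17, beta at 0.975 and eta at 0.159.

The same colleague then read bis adduct off the nearest run at equal count. Eta stands beside the first green reading, count 0.182, so about 0.9%. Beta falls between the violet readings at counts 0.669 and 1.13, so about 7.87%. Delta and gamma lie past the last violet count, 1.66, where bis adduct read 12.6% and was still rising, so the colleague expected both above that, gamma ahead.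

The forecast differed on those two. Holding that bis adduct “plateaus at a fixed fraction of converted substrate”, it named gamma, with 8% for delta, 11% for gamma, 6% for beta and 0.8% for eta.

**Result**

Gamma led with 34.3%, then delta 24.5%, beta 7.69% and eta 0.895%. The forecast's gamma figure is close to the last violet reading taken over. Delta's count of 2.17 lies beside gamma's at 1.25 min, 2.24, and the two flasks stand close at those counts: delta ended with 24.5% bis adduct and 18.7% substrate, gamma at 1.25 min held 25.1% and 17.9%.

    substrate + coupling partner → single product (k = 0.00949 M⁻¹ s⁻¹, Ea = 56.0 kJ mol⁻¹)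
    coupling partner + single product → bis adduct (k = 0.00832 M⁻¹ s⁻¹, Ea = 57.0 kJ mol⁻¹)
    coupling partner + bis adduct → tris adduct (k = 0.00200 M⁻¹ s⁻¹, Ea = 58.0 kJ mol⁻¹)
    coupling partner + tris adduct → tetra adduct (k = 0.00930 M⁻¹ s⁻¹, Ea = 70.0 kJ mol⁻¹)
    bis adduct ⇌ isomer of the product (K = 2.66, k = 0.0345 s⁻¹, Ea = 102 kJ mol⁻¹, ΔH = −44.0 kJ mol⁻¹)
    (constants at 70 °C)

The eta flask run at 65 °C counts 0.737, which leaves 47.9% substrate and lies just past the violet reading at 2.00 min, so bis adduct should stand a little above 5.2%. The computed flask holds 50.2% substrate and 6.24% bis adduct.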